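Assumption: methyl 3,5-dihydroxybenzoate, 2-methylbut-3-en-2-ol and 2,4-dihydroxybenzaldehyde are taken as the commercial starting materials; the methyl ester is used so that only the two phenols of ring B need protection.

## Analysis of the target

Mulberrofuran V (15) is a 2-arylbenzofuran without any stereocenter: a benzofuran (benzo ring A fused to the furan ring) with a hydroxyl group at C6 carries a resorcinol ring B at C2. Ring B is pentasubstituted: C1' is bonded to benzofuran C2, C2' and C6' each bear a 3-methylbut-2-enyl (prenyl) group, C3' and C5' bear hydroxyl groups, and only C4' bears hydrogen. Both alkenes end in two methyl groups, so there is no double-bond geometry to set, and every selectivity problem is one of position. The sensitive groups are the three free phenols on electron-rich rings, the nucleophilic C3 of the benzofuran and, above all, the two prenyl groups: each sits ortho to a phenol and closes to a 2,2-dimethylchroman under strong acid, and hydrogenolysis or strong Lewis acids would attack the alkenes, which narrows the choice of protecting groups. The synthesis is hard because the prenyl groups occupy the two most crowded carbons of ring B, on both sides of the biaryl bond. Electrophilic prenylation of a 5-arylresorcinol would give mixtures of O-alkylation, attack at C4' between the oxygens and incomplete attack at C2' and C6', and a cross-coupling at C1' would have to join a doubly ortho-substituted carbon. The strategy rests on one feature: ring B has a mirror plane through C1' and C4', C2' and C6' are exactly the two carbons ortho to C1', and the atom attached to C1' is furan C2, which has the oxidation level of a carboxyl carbon once O1–C2 and C2=C3 are disconnected. A carboxyl group on C1' can therefore direct a metal to C2' and C6', cannot reach C4', and afterwards becomes C2 of the benzofuran.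

## Retrosynthetic reasoning

Protecting groups. The three phenols of 15 are freed last. Acidic methanolysis of two MOM ethers leads back to 14, and fluoride cleavage of a triisopropylsilyl ether leads back to 13. MOM is chosen for ring B because it is small enough to sit beside the C–H bonds that must be functionalised, survives phosphate base, ylide chemistry and fluoride, and comes off under acid mild enough for ortho-prenylphenols. The ring-A oxygen carries a bulky silyl group instead because it must survive hydrogen bromide when the phosphonium salt is made. The silyl ether is removed first so that the acid step ends directly in 15.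

Furan ring. In 13 the O1–C2 and C2=C3 bonds are cut, giving the acid chloride 11 and the phosphonium salt 10. In the forward direction the phenol of 10 is acylated to 12, whose ylide attacks the ester carbonyl and expels the phosphine oxide. The cut is made here and not at the C2–C1' biaryl bond because a coupling at C1' would be doubly ortho-hindered and would leave the C1' substituent without an earlier role. The Wittig closure turns a carboxyl carbon on C1' into C2, and that carboxyl group is what the prenylation needs as its directing group. Preparing the ring-A fragment separately keeps the sequence after the prenylation short.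

Ring-A fragment. The C–P bond of 10 is cut to the salicyl alcohol 9, which ionises easily under acid because of its ortho and para oxygens. 9 comes from aldehyde 8 by hydride reduction, and 8 from 7 by silylation of the hydroxyl group that is not hydrogen-bonded to the formyl group.

Acid chloride. 11 is traced to acid 6. The forward reaction must activate a doubly ortho-substituted acid without releasing hydrogen chloride, which would attack the MOM ethers and the prenyl alkenes, so a neutral chloroenamine reagent is used.

Prenyl groups (key disconnection). In 6 the C2'–CH2 and C6'–CH2 bonds are cut, giving acid 3 and two molecules of the tertiary allylic alcohol 4; the mono-prenylated acid 5 lies on the way. These bonds are chosen because both carbons are ortho to the carboxyl group, so one directing group serves both, and because the symmetry of 3 makes the two events equivalent. The gain is that the crowded 1,2,3,5,6-pattern is installed on a simple acid in one operation, without halogenation or a stoichiometric organometallic reagent. The forward reaction must metalate a C–H bond flanked by the carboxylate and an OMOM group, deliver the linear prenyl isomer, and do so twice.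

Ring-B acid. 3 is traced through its methyl ester 2 to 1 by saponification and twofold MOM protection, two routine steps that place all the risk in the prenylation.

## Alternatives that were turned down

Alternative 1: Ring B would be assembled from open pieces by a benzannulation. The disconnection cuts C3'–C4' and C5'–C6' and leads to the racemic cyclobutenone A2, 2,4-bis(3-methylbut-2-enyl)-3-[6-(triisopropylsilyloxy)benzofuran-2-yl]cyclobut-2-en-1-one, and the siloxyalkyne A3, ethynyl triisopropylsilyl ether. In the forward step heat opens A2 to a vinylketene, A3 adds to the ketene in a [2+2] cycloaddition, the new vinylcyclobutenone opens again, and the dienylketene closes by 6π electrocyclisation. Tautomerisation gives the phenol A1, 2,4-bis(3-methylbut-2-enyl)-5-(triisopropylsilyloxy)-3-[6-(triisopropylsilyloxy)benzofuran-2-yl]phenol.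
- For: the position of every substituent on ring B follows from the connectivity of A2 and A3. No directing group and no metal are needed, and the step closes a ring and sets five substituents at once, which the chosen step does not do.
- Against: A2 is harder to reach than ring B itself. A cyclobutenone with a benzofuranyl group and two prenyl groups must come from a ketene–alkyne cycloaddition of uncertain regiochemistry, for which the benzofuran and an internal alkyne have to be built first. The prenyl alkene on C4 of A2 can compete with A3 for the ketene at the temperature the ring opening needs. The differentiation of the two ring-B oxygens in A1 is of no use here.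
- Comparison: the benzofuran, the alkyne, the cyclobutenone, the annulation and the deprotection lie in one linear line, which is longer than the seven linear steps of the chosen route. The chosen strategy buys ring B ready-made and adds only two C–C bonds.

Alternative 2: The disconnection is the furan C2=C3 bond, with O1–C2 traced to an aryl ester. In the forward step the ylide of a benzylic phosphonium salt attacks the neighbouring aroyloxy carbonyl and the phosphine oxide is expelled, giving the tris-MOM benzofuran A4, 2-[3,5-bis(methoxymethoxy)-2,6-bis(3-methylbut-2-enyl)phenyl]-6-(methoxymethoxy)benzofuran.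
- For: the closure is well precedented and driven by aromatisation. With the same protecting group on all three oxygens A4 needs a single deprotection, one step fewer at the end than the chosen route; on this point the alternative is stronger.
- Against: as the central idea it leaves open where the 2,6-diprenylated benzoyl unit comes from. By classical means (twofold halogenation, twofold cross-coupling, cleavage of a shielded ester) the two C–C bonds cost three steps and a stoichiometric tin or boron reagent. Uniform MOM protection also forces the phosphonium salt to be built on the ester by reduction, bromination and quaternisation, which puts about five linear steps on advanced material and risks acyl migration to the benzylic oxygen.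
- Comparison: the chosen route uses the same closure as a supporting step (step 8, through 12), so on the ring closure the two are equal, and alternative 2 is stronger in that each of its steps has direct precedent. The chosen strategy offers a one-step access to 6 and a convergent use of the closure.

Alternative 3: Ring B would be formed by a Diels–Alder reaction that cuts C6'–C1' and C2'–C3'. The pieces are the silyl diene A6, 1-methoxy-7-methyl-1,3-bis(trimethylsilyloxy)octa-1,3,6-triene, and the alkynoate A7, methyl 3-[6-(methoxymethoxy)benzofuran-2-yl]prop-2-ynoate. The nucleophilic terminus of A6 adds to the β-carbon of A7, and elimination of the alkoxy group aromatises the adduct to A5, methyl 2,4-dihydroxy-6-[6-(methoxymethoxy)benzofuran-2-yl]-5-(3-methylbut-2-enyl)benzoate.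
- For: the regiochemistry is the normal one for such dienes, the resorcinol oxygens appear directly, and the benzofuran is already in place. C2' and C6' come out differentiated, which would be better than the chosen route for unsymmetrical analogues.
- Against: A5 carries a methoxycarbonyl group on C2' where the target has a prenyl group. Converting it needs reduction, activation and an sp3 coupling at a carbon flanked by a free phenol (ortho-quinone methide formation) and by the benzofuranyl group, three to four further steps. A7 is a β-aryl alkynoate and a sluggish dienophile for a moisture-sensitive diene substituted at its reacting terminus. Only one prenyl group arrives with the ring, so the symmetry of ring B is not used.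
- Comparison: differentiation of C2' and C6' is not needed for this target. The chosen strategy treats both carbons alike and finishes both prenyl groups in one step.

Key step: step 3

## Route

Step 1
Reactants: 1 methyl 3,5-dihydroxybenzoate
Product: 2 methyl 3,5-bis(methoxymethoxy)benzoate
Conditions: NaH (2.5 equiv), MOMCl (2.6 equiv), DMF, 0 °C to rt
Reagents that add atoms: chloromethyl methyl ether, COCCl
Why: Williamson-type O-alkylation of the two phenoxides by the very reactive α-chloro ether; the methyl ester is inert to these conditions.

Step 2
Reactants: 2 methyl 3,5-bis(methoxymethoxy)benzoate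
Product: 3 3,5-bis(methoxymethoxy)benzoic acid
Conditions: LiOH·H2O (3 equiv), THF/MeOH/H2O, 40 °C; then cold 1 M HCl to pH 4
Reagents that add atoms: lithium hydroxide, [Li+].[OH-]
Why: Saponification of an unhindered methyl benzoate; MOM aryl ethers are stable to base and to a brief cold acidification to pH 4.

Step 3
Reactants: 3 3,5-bis(methoxymethoxy)benzoic acid; 4 2-methylbut-3-en-2-ol
Product: 6 3,5-bis(methoxymethoxy)-2,6-bis(3-methylbut-2-enyl)benzoic acid, via mono-prenylated acid 5 (not isolated)
Conditions: 4 (6 equiv), [Ru(p-cymene)Cl2]2 (5 mol%), K3PO4 (0.5 equiv), Cl3CCH2OH, 60 °C, argon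
Reagents that add atoms: none
Why: Ruthenium-catalysed carboxylate-directed ortho C–H allylation of a benzoic acid with an allylic alcohol, run twice on the same ring. The potassium carboxylate of 3 binds divalent ruthenium, and carboxylate-assisted deprotonative metalation of an ortho C–H bond gives a five-membered ruthenacycle; the neighbouring OMOM group acidifies that C–H bond and is small enough to admit the metal. The vinyl group of 4 inserts into the aryl–ruthenium bond with the aryl group going to the unsubstituted CH2 terminus, away from the quaternary carbinol carbon, and syn β-hydroxide elimination releases the ArCH2–CH=C(CH3)2 unit and a divalent ruthenium hydroxide, so no oxidant is needed and the metal keeps its oxidation state. Protonation by the next molecule of acid closes the cycle, and the same sequence on 5 at the second ortho carbon should give 6. The closest known reaction is the ortho allylation of benzoic acids with allyl alcohols and allyl acetates under [Ru(p-cymene)Cl2]2 and K3PO4, in which acids with two free ortho positions can be allylated twice. No ring is closed and no stereocenter is formed. Three selectivities are needed: site selectivity, secured by the carboxylate because a five-membered metallacycle reaches only C2 and C6 and never C4 between the oxygens; linear rather than branched attachment, which follows from the insertion regiochemistry on a 1,1-dimethylallyl alcohol; and β-hydroxide rather than β-hydride elimination, favoured because the hydroxyl group is held next to ruthenium and its loss gives the trisubstituted alkene.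

Step 4
Reactants: 7 2,4-dihydroxybenzaldehyde
Product: 8 2-hydroxy-4-(triisopropylsilyloxy)benzaldehyde
Conditions: TIPSCl (1.05 equiv), imidazole (2.2 equiv), CH2Cl2, 0 °C to rt
Reagents that add atoms: chlorotriisopropylsilane, CC(C)[Si](Cl)(C(C)C)C(C)C
Why: Selective O-silylation; the 2-hydroxyl group is tied up in a hydrogen bond to the formyl group and flanked by it, so the bulky silyl chloride should react at the 4-hydroxyl group.

Step 5
Reactants: 8 2-hydroxy-4-(triisopropylsilyloxy)benzaldehyde
Product: 9 2-(hydroxymethyl)-5-(triisopropylsilyloxy)phenol
Conditions: NaBH4 (1.0 equiv), THF/MeOH, 0 °C; then sat. aq. NH4Cl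
Reagents that add atoms: none
Why: Borohydride reduction of an aryl aldehyde to the benzylic alcohol; the aryl triisopropylsilyl ether withstands the brief exposure to alkoxide at 0 °C.

Step 6
Reactants: 9 2-(hydroxymethyl)-5-(triisopropylsilyloxy)phenol
Product: 10 [2-hydroxy-4-(triisopropylsilyloxy)benzyl]triphenylphosphonium bromide
Conditions: PPh3·HBr (1.05 equiv), MeCN, rt to 45 °C
Reagents that add atoms: triphenylphosphonium bromide, [Br-].c1ccc([PH+](c2ccccc2)c2ccccc2)cc1
Why: Acid-promoted ionisation of the salicyl alcohol (benzylic cation or ortho-quinone methide, stabilised by the ortho and para oxygens) and capture by the phosphine, the standard preparation of 2-hydroxybenzylphosphonium salts; the hindered aryl silyl ether should tolerate the anhydrous acid, which is consumed as the reaction proceeds.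

Step 7
Reactants: 6 3,5-bis(methoxymethoxy)-2,6-bis(3-methylbut-2-enyl)benzoic acid
Product: 11 3,5-bis(methoxymethoxy)-2,6-bis(3-methylbut-2-enyl)benzoyl chloride
Conditions: 1-chloro-N,N,2-trimethylprop-1-en-1-amine (1.3 equiv), CH2Cl2, 0 °C to rt; concentrate, use crude
Reagents that add atoms: 1-chloro-N,N,2-trimethylprop-1-en-1-amine (Ghosez reagent), CC(C)=C(Cl)N(C)C
Why: Acid chloride formation with an α-chloroenamine under neutral conditions; the only by-product is a neutral amide and no hydrogen chloride is released, so the MOM ethers and the prenyl alkenes are not exposed to acid.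

Step 8
Reactants: 11 3,5-bis(methoxymethoxy)-2,6-bis(3-methylbut-2-enyl)benzoyl chloride; 10 [2-hydroxy-4-(triisopropylsilyloxy)benzyl]triphenylphosphonium bromide
Product: 13 2-[3,5-bis(methoxymethoxy)-2,6-bis(3-methylbut-2-enyl)phenyl]-6-(triisopropylsilyloxy)benzofuran, via ester phosphonium bromide 12 (not isolated)
Conditions: 10 (1.15 equiv), Et3N (4 equiv), toluene, rt, then 110 °C
Reagents that add atoms: none
Why: Intramolecular Wittig reaction of an ester (Hercouet–Le Corre benzofuran synthesis): the phenoxide of 10 is O-acylated to 12, the amine forms the benzylic ylide, and its attack on the adjacent ester carbonyl closes the five-membered ring (5-exo-trig) and expels the phosphine oxide to give the aromatic furan; a slight excess of 10 suppresses C-acylation of the ylide.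

Step 9
Reactants: 13 2-[3,5-bis(methoxymethoxy)-2,6-bis(3-methylbut-2-enyl)phenyl]-6-(triisopropylsilyloxy)benzofuran
Product: 14 2-[3,5-bis(methoxymethoxy)-2,6-bis(3-methylbut-2-enyl)phenyl]benzofuran-6-ol
Conditions: TBAF (1.1 equiv), AcOH (1.1 equiv), THF, 0 °C
Reagents that add atoms: none
Why: Fluoride cleavage of an aryl silyl ether, driven by the Si–F bond; acetic acid buffers the phenoxide, and MOM ethers and alkenes are inert.

Step 10
Reactants: 14 2-[3,5-bis(methoxymethoxy)-2,6-bis(3-methylbut-2-enyl)phenyl]benzofuran-6-ol
Product: 15 Mulberrofuran V, 5-(6-hydroxybenzofuran-2-yl)-4,6-bis(3-methylbut-2-enyl)benzene-1,3-diol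
Conditions: HCl (ca. 1 M, from conc. aq. HCl) in degassed MeOH, 45 °C, argon; stop at full conversion
Reagents that add atoms: none
Why: Acid-catalysed acetal exchange (methanolysis) of the two aryl MOM ethers; the oxocarbenium pathway of the acetal is much faster than protonation of a trisubstituted alkene, so dilute acid at moderate temperature should free the phenols before the prenyl groups cyclise.

## Compound list

1 | methyl 3,5-dihydroxybenzoate | COC(=O)c1cc(O)cc(O)c1 | starting material
2 | methyl 3,5-bis(methoxymethoxy)benzoate | COCOc1cc(OCOC)cc(C(=O)OC)c1 | intermediate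
3 | 3,5-bis(methoxymethoxy)benzoic acid | COCOc1cc(OCOC)cc(C(=O)O)c1 | intermediate
4 | 2-methylbut-3-en-2-ol | C=CC(C)(C)O | starting material
5 | 3,5-bis(methoxymethoxy)-2-(3-methylbut-2-enyl)benzoic acid | CC(C)=CCc1c(OCOC)cc(OCOC)cc1C(=O)O | intermediate (not isolated)
6 | 3,5-bis(methoxymethoxy)-2,6-bis(3-methylbut-2-enyl)benzoic acid | CC(C)=CCc1c(OCOC)cc(OCOC)c(CC=C(C)C)c1C(=O)O | intermediate
7 | 2,4-dihydroxybenzaldehyde | O=Cc1ccc(O)cc1O | starting material
8 | 2-hydroxy-4-(triisopropylsilyloxy)benzaldehyde | CC(C)[Si](Oc1ccc(C=O)c(O)c1)(C(C)C)C(C)C | intermediate
9 | 2-(hydroxymethyl)-5-(triisopropylsilyloxy)phenol | CC(C)[Si](Oc1ccc(CO)c(O)c1)(C(C)C)C(C)C | intermediate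
10 | [2-hydroxy-4-(triisopropylsilyloxy)benzyl]triphenylphosphonium bromide | CC(C)[Si](Oc1ccc(C[P+](c2ccccc2)(c2ccccc2)c2ccccc2)c(O)c1)(C(C)C)C(C)C.[Br-] | intermediate
11 | 3,5-bis(methoxymethoxy)-2,6-bis(3-methylbut-2-enyl)benzoyl chloride | CC(C)=CCc1c(OCOC)cc(OCOC)c(CC=C(C)C)c1C(Cl)=O | intermediate
12 | {2-[3,5-bis(methoxymethoxy)-2,6-bis(3-methylbut-2-enyl)benzoyloxy]-4-(triisopropylsilyloxy)benzyl}triphenylphosphonium bromide | CC(C)=CCc1c(OCOC)cc(OCOC)c(CC=C(C)C)c1C(=O)Oc1cc(O[Si](C(C)C)(C(C)C)C(C)C)ccc1C[P+](c1ccccc1)(c1ccccc1)c1ccccc1.[Br-] | intermediate (not isolated)
13 | 2-[3,5-bis(methoxymethoxy)-2,6-bis(3-methylbut-2-enyl)phenyl]-6-(triisopropylsilyloxy)benzofuran | CC(C)=CCc1c(OCOC)cc(OCOC)c(CC=C(C)C)c1-c1cc2ccc(O[Si](C(C)C)(C(C)C)C(C)C)cc2o1 | intermediate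
14 | 2-[3,5-bis(methoxymethoxy)-2,6-bis(3-methylbut-2-enyl)phenyl]benzofuran-6-ol | CC(C)=CCc1c(OCOC)cc(OCOC)c(CC=C(C)C)c1-c1cc2ccc(O)cc2o1 | intermediate
15 | Mulberrofuran V, 5-(6-hydroxybenzofuran-2-yl)-4,6-bis(3-methylbut-2-enyl)benzene-1,3-diol | CC(C)=CCc1c(O)cc(O)c(CC=C(C)C)c1-c1cc2ccc(O)cc2o1 | target

## Step count and least certain steps

Total: 10 steps. Longest linear sequence: 7 steps (steps 1, 2, 3, 7, 8, 9, 10, from 1 to 15); the ring-A branch (steps 4 to 6) joins at step 8.

Step 3 (key step). The most likely failure is that the second C–H ruthenation does not occur. Each ortho C–H bond is squeezed between the carboxylate and an OMOM group, and after the first prenylation the carboxylate is twisted out of the ring plane, so the reaction may stall at 5. Lactonisation of the carboxylate onto a prenyl alkene is a lesser side path. The fallback sets out from ester 2 and comes back at acid 6. N-Bromosuccinimide (2.1 equiv, MeCN) should brominate 2 at the two carbons that are para to one OMOM group and ortho to the other, giving methyl 2,6-dibromo-3,5-bis(methoxymethoxy)benzoate F1. A twofold Stille coupling with tributyl(3-methylbut-2-enyl)stannane (Pd(PPh3)4, a zerovalent palladium catalyst, DMF, 100 °C) should give methyl 3,5-bis(methoxymethoxy)-2,6-bis(3-methylbut-2-enyl)benzoate F2. Because the carbonyl group of F2 is shielded on both sides, the ester is cleaved by SN2 attack of NaSEt on the methyl group (DMF, 80 °C) and not by saponification; acidification gives 6.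

Step 8. The ylide may attack the ester carbonyl too slowly, because the carbonyl is flanked by two ortho CH2 groups. The sequence would then stall at 12, which is lost by ester cleavage on work-up, or the ylide would be acylated at carbon by a second molecule of 11. The fallback sets out from 6 and comes back at 13, moving the bond formation away from the hindered carbon. LiAlH4 (THF, 0 °C to rt) should reduce 6 to [3,5-bis(methoxymethoxy)-2,6-bis(3-methylbut-2-enyl)phenyl]methanol F3, and MnO2 (CH2Cl2) should oxidise it to 3,5-bis(methoxymethoxy)-2,6-bis(3-methylbut-2-enyl)benzaldehyde F4. Ohira–Bestmann homologation (dimethyl (1-diazo-2-oxopropyl)phosphonate, K2CO3, MeOH) should give 3-ethynyl-1,5-bis(methoxymethoxy)-2,4-bis(3-methylbut-2-enyl)benzene F5. Sonogashira coupling of F5 with 2-iodo-5-(triisopropylsilyloxy)phenol F6 (made from commercial 4-iodoresorcinol by silylation of the unhindered hydroxyl group) under Pd(PPh3)2Cl2, CuI and Et3N in DMF at 60 °C, with 5-endo-dig cyclisation of the phenol onto the alkyne in the same flask, should give 13.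

Step 10. Under the acid needed for MOM removal, a freed phenol may add to the neighbouring prenyl alkene (chroman formation), or methanol may add across the alkene. The fallback sets out from 13 and comes back at 15, bypassing 14, and never exposes a free ortho-prenylphenol to protic acid. TESOTf and 2,2'-bipyridyl (CH2Cl2, 0 °C to rt) transfer the methoxymethyl groups to the bipyridyl and leave aryl triethylsilyl ethers, giving 2-[3,5-bis(triethylsilyloxy)-2,6-bis(3-methylbut-2-enyl)phenyl]-6-(triisopropylsilyloxy)benzofuran F7. TBAF buffered with AcOH (THF, 0 °C) should then remove all three silyl groups and give 15.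

Step 6. The silyl ether may be partly lost under hydrogen bromide, and the ortho-quinone methide may oligomerise before the phosphine captures it. The fallback sets out from 8 (with 11) and comes back at 12, building the phosphonium salt under neutral conditions on the ester. Acylation of 8 with 11 (Et3N, cat. DMAP, CH2Cl2) should give 2-formyl-5-(triisopropylsilyloxy)phenyl 3,5-bis(methoxymethoxy)-2,6-bis(3-methylbut-2-enyl)benzoate F8. NaBH4 (THF/MeOH, −20 °C) should give 2-(hydroxymethyl)-5-(triisopropylsilyloxy)phenyl 3,5-bis(methoxymethoxy)-2,6-bis(3-methylbut-2-enyl)benzoate F9; the hindered aroyl group should resist migration to the benzylic oxygen. Appel bromination (CBr4, PPh3, CH2Cl2, 0 °C) should give 2-(bromomethyl)-5-(triisopropylsilyloxy)phenyl 3,5-bis(methoxymethoxy)-2,6-bis(3-methylbut-2-enyl)benzoate F10, and PPh3 in toluene at 80 °C should give 12, which is carried on with Et3N in hot toluene as in step 8.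

## Further compounds

F1 | step 3 | methyl 2,6-dibromo-3,5-bis(methoxymethoxy)benzoate | COCOc1cc(OCOC)c(Br)c(C(=O)OC)c1Br
F2 | step 3 | methyl 3,5-bis(methoxymethoxy)-2,6-bis(3-methylbut-2-enyl)benzoate | COC(=O)c1c(CC=C(C)C)c(OCOC)cc(OCOC)c1CC=C(C)C
F3 | step 8 | [3,5-bis(methoxymethoxy)-2,6-bis(3-methylbut-2-enyl)phenyl]methanol | CC(C)=CCc1c(OCOC)cc(OCOC)c(CC=C(C)C)c1CO
F4 | step 8 | 3,5-bis(methoxymethoxy)-2,6-bis(3-methylbut-2-enyl)benzaldehyde | CC(C)=CCc1c(OCOC)cc(OCOC)c(CC=C(C)C)c1C=O
F5 | step 8 | 3-ethynyl-1,5-bis(methoxymethoxy)-2,4-bis(3-methylbut-2-enyl)benzene | CC(C)=CCc1c(OCOC)cc(OCOC)c(CC=C(C)C)c1C#C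
F6 | step 8 | 2-iodo-5-(triisopropylsilyloxy)phenol | Oc1cc(O[Si](C(C)C)(C(C)C)C(C)C)ccc1I
F7 | step 10 | 2-[3,5-bis(triethylsilyloxy)-2,6-bis(3-methylbut-2-enyl)phenyl]-6-(triisopropylsilyloxy)benzofuran | CC[Si](CC)(CC)Oc1cc(O[Si](CC)(CC)CC)c(CC=C(C)C)c(-c2cc3ccc(O[Si](C(C)C)(C(C)C)C(C)C)cc3o2)c1CC=C(C)C
F8 | step 6 | 2-formyl-5-(triisopropylsilyloxy)phenyl 3,5-bis(methoxymethoxy)-2,6-bis(3-methylbut-2-enyl)benzoate | CC(C)=CCc1c(OCOC)cc(OCOC)c(CC=C(C)C)c1C(=O)Oc1cc(O[Si](C(C)C)(C(C)C)C(C)C)ccc1C=O
F9 | step 6 | 2-(hydroxymethyl)-5-(triisopropylsilyloxy)phenyl 3,5-bis(methoxymethoxy)-2,6-bis(3-methylbut-2-enyl)benzoate | CC(C)=CCc1c(OCOC)cc(OCOC)c(CC=C(C)C)c1C(=O)Oc1cc(O[Si](C(C)C)(C(C)C)C(C)C)ccc1CO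
F10 | step 6 | 2-(bromomethyl)-5-(triisopropylsilyloxy)phenyl 3,5-bis(methoxymethoxy)-2,6-bis(3-methylbut-2-enyl)benzoate | CC(C)=CCc1c(OCOC)cc(OCOC)c(CC=C(C)C)c1C(=O)Oc1cc(O[Si](C(C)C)(C(C)C)C(C)C)ccc1CBr
A1 | alternative 1 | 2,4-bis(3-methylbut-2-enyl)-5-(triisopropylsilyloxy)-3-[6-(triisopropylsilyloxy)benzofuran-2-yl]phenol | CC(C)=CCc1c(O)cc(O[Si](C(C)C)(C(C)C)C(C)C)c(CC=C(C)C)c1-c1cc2ccc(O[Si](C(C)C)(C(C)C)C(C)C)cc2o1
A2 | alternative 1 | 2,4-bis(3-methylbut-2-enyl)-3-[6-(triisopropylsilyloxy)benzofuran-2-yl]cyclobut-2-en-1-one (racemic) | CC(C)=CCC1C(=O)C(CC=C(C)C)=C1c1cc2ccc(O[Si](C(C)C)(C(C)C)C(C)C)cc2o1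
A3 | alternative 1 | ethynyl triisopropylsilyl ether | C#CO[Si](C(C)C)(C(C)C)C(C)C
A4 | alternative 2 | 2-[3,5-bis(methoxymethoxy)-2,6-bis(3-methylbut-2-enyl)phenyl]-6-(methoxymethoxy)benzofuran | CC(C)=CCc1c(OCOC)cc(OCOC)c(CC=C(C)C)c1-c1cc2ccc(OCOC)cc2o1
A5 | alternative 3 | methyl 2,4-dihydroxy-6-[6-(methoxymethoxy)benzofuran-2-yl]-5-(3-methylbut-2-enyl)benzoate | COC(=O)c1c(O)cc(O)c(CC=C(C)C)c1-c1cc2ccc(OCOC)cc2o1
A6 | alternative 3 | 1-methoxy-7-methyl-1,3-bis(trimethylsilyloxy)octa-1,3,6-triene (alkene geometry not specified) | COC(O[Si](C)(C)C)=CC(O[Si](C)(C)C)=CCC=C(C)C
A7 | alternative 3 | methyl 3-[6-(methoxymethoxy)benzofuran-2-yl]prop-2-ynoate | COC(=O)C#Cc1cc2ccc(OCOC)cc2o1
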